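**Plan**

1. Locants are those of the longipinane skeleton: C1 ring ketone, C3 CH(CH3), C4/C5/C10/C11 cyclobutane, C6 C(CH3)2, C7 and C9 ester carbons, C8 the CH2 between them. Ring A = C10–C11–C1–C2–C3–C4; ring B = C4–C5–C6–C7–C9–C10, the six-membered precursor of the seven-membered ring.
2. Retrosynthesis: cut both ester C–O bonds; take the C9 carbinol back to a ketone and the C7 oxygen back to a C7=C8 enone; contract the ring C5–C6–C7–C8–C9–C10–C11 to ring B by taking out C8 (bonds C7–C8 and C8–C9), which then sits as the CH2 of a cyclopropane fused across C7–C9; finally cut the cyclobutane bond C5–C11, one C6–CH3 bond, and the Diels–Alder bonds C10–C11 and C3–C4.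
3. Forward: ring B (from the quinone) → ring A (Diels–Alder) → temporary cyclopropane on C7–C9 → cyclobutane (C11 enolate displaces a C5 mesylate) → seven-membered ring last, by oxidative opening of the cyclopropane.
4. Enabling feature: the C9 carbonyl lies between quaternary C10 and C7, so its enol ether can form only toward C7, and the target has oxygen on C7 and C9 with one CH2 (C8) between them, which is the pattern a ring-enlarged, β-functionalised ketone leaves. The cyclopropane also masks the C9 ketone while the cyclobutane is closed.
5. Stereochemistry: C10, C4 and C3 from one catalytic enantioselective endo Diels–Alder; C5 by Mitsunobu inversion then SN2 inversion; C11 fixed by the bicyclic ring; C7 by ligand-controlled conjugate borylation; C9 by hydroxyl-directed 1,3-anti reduction; the (Z)-alkenes come in with angelic acid, one ester per step.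

Key step: step 11

Assumption: the sense of induction of the oxazaborolidinium catalyst (step 2) and of the CuCl–bisphosphine catalyst (step 12) is taken from the accepted models; if either proves opposite, the mirror-image catalyst is used.

Assumption: in the stepwise esterification the C9 hydroxyl is taken to react before the C7 hydroxyl; the diester is the same whichever hydroxyl reacts first.

Remark: in the bicyclic intermediates β is the face of ring B that carries the C10 methyl and H4; ring A leaves ring B on the α face.

**Route**

Step 1
Reactants: 1 (E)-pent-3-en-2-one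
Product: 2 (E)-2-(triisopropylsilyloxy)penta-1,3-diene
Conditions: LiN(i-Pr)2, THF, −78 °C; then i-Pr3SiOTf, −78 to 0 °C
Reagents that add atoms: triisopropylsilyl trifluoromethanesulfonate, CC(C)[Si](C(C)C)(C(C)C)OS(=O)(=O)C(F)(F)F
Why: Kinetic deprotonation of the enone at the α′-methyl group and O-silylation of the cross-conjugated enolate (silyl dienol ether formation) should give the 2-silyloxy diene with the (E)-propenyl unit untouched.

Step 2
Reactants: 2 (E)-2-(triisopropylsilyloxy)penta-1,3-diene; 3 2,5-dimethyl-1,4-benzoquinone
Product: 4 Diels–Alder adduct (cis-fused silyl enol ether enedione)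
Conditions: oxazaborolidinium bis(trifluoromethanesulfonyl)imide from (R)-α,α-diphenylprolinol and o-tolylboronic acid (20 mol %), CH2Cl2, −78 to −40 °C
Reagents that add atoms: none
Why: Enantioselective Lewis acid-catalysed Diels–Alder reaction: the boron cation binds the quinone carbonyl beside its vinylic C–H, so the nucleophilic CH2 terminus of the diene should add to the methyl-bearing β-carbon (C10) and the methyl-bearing terminus to C4, the endo transition state puts the C3 methyl cis to the C5 carbonyl, and the shielded catalyst face sets the absolute configuration of C10, C4 and C3 together.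

Step 3
Reactants: 4 Diels–Alder adduct
Product: 5 5α-allylic alcohol
Conditions: NaBH4, CeCl3·7H2O, MeOH, −78 °C
Reagents that add atoms: none
Why: Luche 1,2-reduction: the C5 carbonyl (next to the ring-fusion CH) is less hindered than the C9 carbonyl (next to quaternary C10), and hydride should enter from the convex β face, leaving the hydroxyl α, cis to ring A.

Step 4
Reactants: 5 5α-allylic alcohol
Product: 6 5β-(4-nitrobenzoate)
Conditions: 4-nitrobenzoic acid, PPh3, DIAD, THF, 0 °C to rt
Reagents that add atoms: 4-nitrobenzoic acid, O=C(O)c1ccc(cc1)[N+](=O)[O-]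
Why: Mitsunobu esterification with SN2 inversion at the allylic C5 carbinol (the carboxylate enters from the open convex face) places the oxygen trans to ring A, as the later backside displacement requires.

Step 5
Reactants: 6 5β-(4-nitrobenzoate)
Product: 8 5β-hydroxy enone ketone, via 5β-alcohol silyl enol ether 7 (not isolated)
Conditions: K2CO3 (cat.), MeOH, 0 °C; then 1 M HCl, THF, rt
Reagents that add atoms: none
Why: Transesterification of the activated nitrobenzoate followed by acid hydrolysis of the silyl enol ether should unveil the C5 alcohol and the C1 ketone without touching a stereocentre (C3 is β to the new ketone).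

Step 6
Reactants: 8 5β-hydroxy enone ketone
Product: 9 bis(triethylsilyl) compound (C5 silyl ether and C9 silyl enol ether)
Conditions: Me2CuLi, Et3SiCl, Et3N, THF/Et2O, −78 to −20 °C
Reagents that add atoms: lithium dimethylcuprate, [Li+].C[Cu-]C; chlorotriethylsilane, CC[Si](Cl)(CC)CC
Why: Et3SiCl-accelerated 1,4-addition of Me2CuLi to the β-methyl enone should create the C6 gem-dimethyl carbon (no new stereocentre) and trap the enolate regiospecifically as the C9(OSiEt3)=C7 enol ether while the C5 hydroxyl is silylated and the saturated C1 ketone stays untouched at low temperature.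

Step 7
Reactants: 9 bis(triethylsilyl) compound
Product: 10 siloxycyclopropane
Conditions: Et2Zn, CH2I2, CH2Cl2, 0 °C to rt
Reagents that add atoms: diiodomethane, ICI
Why: Simmons–Smith cyclopropanation of the electron-rich silyl enol ether installs C8 across C7–C9, the carbenoid EtZnCH2I expected on the β face because C11 of ring A shields the α face; the cyclopropane configuration is erased in step 11.

Step 8
Reactants: 10 siloxycyclopropane
Product: 11 5β-alcohol
Conditions: HF·pyridine, pyridine, THF, 0 °C
Reagents that add atoms: none
Why: Buffered fluoride desilylation should discriminate by hindrance, cleaving the secondary C5 silyl ether and leaving the tertiary cyclopropyl silyl ether.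

Step 9
Reactants: 11 5β-alcohol
Product: 12 5β-mesylate
Conditions: MsCl, Et3N, CH2Cl2, 0 °C
Reagents that add atoms: methanesulfonyl chloride, CS(=O)(=O)Cl
Why: Sulfonylation of the hindered secondary alcohol through sulfene gives the leaving group with retention at C5.

Step 10
Reactants: 12 5β-mesylate
Product: 13 tetracyclic siloxycyclopropane ketone
Conditions: KOt-Bu, t-BuOH/THF, rt to 45 °C
Reagents that add atoms: none
Why: Intramolecular ketone enolate C-alkylation (4-exo-tet) under equilibrating conditions: only the C11 enolate, axial on ring B and 1,3 to C5, can reach the backside of the equatorial C5 mesylate, so the cyclobutane should close with inversion at C5 and the only possible configuration at C11, while the cyclopropane keeps C7 from enolising and closing a three-membered ring instead.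

Step 11
Reactants: 13 tetracyclic siloxycyclopropane ketone
Product: 15 longipin-7-ene-1,9-dione, via 7-chloro diketone 14 (not isolated)
Conditions: FeCl3 (2.5 equiv), pyridine, DMF, 0 °C to rt; then NaOAc, MeOH, 60 °C
Reagents that add atoms: iron trichloride, Cl[Fe](Cl)Cl (its chlorine is carried by 14 only)
Why: Ito–Saegusa oxidative ring enlargement of a siloxycyclopropane: FeCl3 turns the silyl ether into the cyclopropanolate ROFeCl2 and oxidises it by inner-sphere electron transfer to the cyclopropyloxy radical, which releases the three-ring strain by β-scission of the internal C7–C9 bond, leaving the C9 ketone in a seven-membered ring and a secondary radical at C7 that takes chlorine from a second FeCl3 to give 14. NaOAc then removes HCl by E1cB elimination through the C8 enolate, the only enolisable position of the C9 ketone because C10 is quaternary, giving the C7=C8 enone. The seven-membered ring is therefore not closed by a cyclisation but arises by fragmentation of the zero-atom bridge of the bicyclo[4.1.0]heptane unit, that is by insertion of C8 between C7 and C9 of ring B. No lasting stereocentre is made: C7 of 14 becomes sp2 and the cyclopropane stereocentres vanish. The step needs cleavage of C7–C9 and not of C8–C9 or C9–C10; this is secured because only the internal bond gives a secondary radical with loss of the cyclopropane strain, the C7 radical is insulated from the cyclobutane by quaternary C6, and the C1 ketone is a bystander.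

Step 12
Reactants: 15 longipin-7-ene-1,9-dione
Product: 17 7-hydroxylongipinane-1,9-dione, via 7-boronate 16 (not isolated)
Conditions: CuCl (10 mol %), (R)-1-[(S)-2-(diphenylphosphino)ferrocenyl]ethyldicyclohexylphosphine, NaOt-Bu (cat.), B2pin2, MeOH, THF, rt; then NaBO3·4H2O, THF/H2O, rt
Reagents that add atoms: sodium perborate, [Na+].OO[B-](O)(O)O; bis(pinacolato)diboron, CC1(C)OB(OC1(C)C)B1OC(C)(C)C(C)(C)O1 (its boron is carried by 16 only)
Why: CuCl-catalysed enantioselective conjugate borylation of the cyclic enone followed by stereoretentive C–B oxidation; the chiral CuCl–bisphosphine catalyst is relied on for the face of C7 because the nearly mirror-symmetric surroundings above the cyclobutane give little substrate bias, and the saturated C1 ketone is no acceptor.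

Step 13
Reactants: 17 7-hydroxylongipinane-1,9-dione
Product: 18 7,9-dihydroxylongipinan-1-one
Conditions: Me4NBH(OAc)3, MeCN/AcOH, −35 °C
Reagents that add atoms: none
Why: Evans–Saksena reduction: the C7 hydroxyl binds the triacetoxyborohydride and delivers hydride intramolecularly to the same face of C9, so the new C9 hydroxyl should be trans (1,3-anti) to the C7 oxygen, and the C1 ketone, lacking a directing hydroxyl, is not reduced.

Step 14
Reactants: 18 7,9-dihydroxylongipinan-1-one; 19 angelic acid
Product: 20 9-O-angeloyl-7-hydroxylongipinan-1-one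
Conditions: 19 (1.1 equiv), 2,4,6-trichlorobenzoyl chloride, Et3N, toluene, rt; then 18, 60 °C
Reagents that add atoms: none
Why: Yamaguchi-type mixed anhydride esterification without a nucleophilic amine catalyst should transfer one (Z)-2-methylbut-2-enoyl group without isomerisation to the (E) isomer, and with one equivalent the C9 hydroxyl should react first because its quaternary neighbour C10 is tied back in the cyclobutane whereas C7 lies beside the gem-dimethyl carbon C6.

Step 15
Reactants: 20 9-O-angeloyl-7-hydroxylongipinan-1-one; 19 angelic acid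
Product: 21 target diangelate
Conditions: 19 (3 equiv), 2,4,6-trichlorobenzoyl chloride, Et3N, toluene, rt; then 20, 80 °C
Reagents that add atoms: none
Why: The same Yamaguchi-type mixed anhydride esterification, now with excess anhydride at higher temperature, should force the remaining neopentyl-type C7 hydroxyl to the second angelate, and leaving out a nucleophilic amine catalyst again guards the (Z) geometry of both esters.

**Compound list**

1 | (E)-pent-3-en-2-one | C/C=C/C(C)=O | starting material
2 | (E)-2-(triisopropylsilyloxy)penta-1,3-diene | C=C(O[Si](C(C)C)(C(C)C)C(C)C)/C=C/C | intermediate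
3 | 2,5-dimethyl-1,4-benzoquinone | CC1=CC(=O)C(C)=CC1=O | starting material
4 | Diels–Alder adduct: cis-fused rings A and B; ring A C11H2–C1(OSi-i-Pr3)=C2H–C3H(α-CH3); ring B C9(=O)–C7H=C6(CH3)–C5(=O); 10β-CH3, 4β-H | C[C@]12CC(O[Si](C(C)C)(C(C)C)C(C)C)=C[C@@H](C)[C@H]1C(=O)C(C)=CC2=O | intermediate
5 | 5α-allylic alcohol of 4 (C9 enone retained) | C[C@]12CC(O[Si](C(C)C)(C(C)C)C(C)C)=C[C@@H](C)[C@H]1[C@@H](O)C(C)=CC2=O | intermediate
6 | 5β-(4-nitrobenzoate), inverted at C5 | C[C@]12CC(O[Si](C(C)C)(C(C)C)C(C)C)=C[C@@H](C)[C@H]1[C@H](OC(=O)c3ccc(cc3)[N+](=O)[O-])C(C)=CC2=O | intermediate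
7 | 5β-alcohol silyl enol ether (not isolated) | C[C@]12CC(O[Si](C(C)C)(C(C)C)C(C)C)=C[C@@H](C)[C@H]1[C@H](O)C(C)=CC2=O | intermediate
8 | 5β-hydroxy enone ketone: C1 ketone, C9(=O)–C7H=C6(CH3), 5β-OH | C[C@]12CC(=O)C[C@@H](C)[C@H]1[C@H](O)C(C)=CC2=O | intermediate
9 | bis(triethylsilyl) compound: 5β-OSiEt3, C6(CH3)2, C9(OSiEt3)=C7 enol ether, C1 ketone | C[C@]12CC(=O)C[C@@H](C)[C@H]1[C@H](O[Si](CC)(CC)CC)C(C)(C)C=C2O[Si](CC)(CC)CC | intermediate
10 | siloxycyclopropane: 9 with C8H2 fused across C7–C9 on the β face (9α-OSiEt3, 7α-H) | C[C@]12CC(=O)C[C@@H](C)[C@H]1[C@H](O[Si](CC)(CC)CC)C(C)(C)[C@@H]3C[C@]23O[Si](CC)(CC)CC | intermediate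
11 | 5β-alcohol of 10 (cyclopropyl silyl ether kept) | C[C@]12CC(=O)C[C@@H](C)[C@H]1[C@H](O)C(C)(C)[C@@H]3C[C@]23O[Si](CC)(CC)CC | intermediate
12 | 5β-methanesulfonate of 11 | C[C@]12CC(=O)C[C@@H](C)[C@H]1[C@H](OS(C)(=O)=O)C(C)(C)[C@@H]3C[C@]23O[Si](CC)(CC)CC | intermediate
13 | tetracyclic ketone: cyclobutane C4–C5–C11–C10 closed, ring B six-membered with the C7–C8–C9 siloxycyclopropane, C1 ketone; C3, C4, C5, C10, C11 as in the target | CC[Si](CC)(CC)O[C@]12C[C@H]1C(C)(C)[C@H]3[C@@H]4[C@H](C)CC(=O)[C@H]3[C@]24C | intermediate
14 | 7-chlorolongipinane-1,9-dione, C7 epimers (not isolated) | ClC1CC(=O)[C@]2(C)[C@@H]3[C@@H]([C@H]2C(=O)C[C@H]3C)C1(C)C | intermediate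
15 | longipin-7-ene-1,9-dione | C1=CC(=O)[C@]2(C)[C@@H]3[C@@H]([C@H]2C(=O)C[C@H]3C)C1(C)C | intermediate
16 | 7-(pinacolboryl)longipinane-1,9-dione, boron in the position of the target's C7 oxygen (not isolated) | CC1(C)OB([C@@H]2CC(=O)[C@]3(C)[C@@H]4[C@@H]([C@H]3C(=O)C[C@H]4C)C2(C)C)OC1(C)C | intermediate
17 | 7-hydroxylongipinane-1,9-dione, C7 as in the target | O[C@@H]1CC(=O)[C@]2(C)[C@@H]3[C@@H]([C@H]2C(=O)C[C@H]3C)C1(C)C | intermediate
18 | 7,9-dihydroxylongipinan-1-one, hydroxyls trans, all centres as in the target | O[C@@H]1C[C@@H](O)[C@]2(C)[C@@H]3[C@@H]([C@H]2C(=O)C[C@H]3C)C1(C)C | intermediate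
19 | angelic acid, (Z)-2-methylbut-2-enoic acid | C/C=C(/C)C(=O)O | starting material
20 | 9-O-angeloyl-7-hydroxylongipinan-1-one: (Z)-2-methylbut-2-enoate on C9, free hydroxyl on C7, all centres as in the target | O[C@@H]1C[C@@H](OC(=O)/C(C)=C\C)[C@]2(C)[C@@H]3[C@@H]([C@H]2C(=O)C[C@H]3C)C1(C)C | intermediate
21 | (3R,4S,5S,7R,9R,10R,11R)-7,9-bis[(Z)-2-methylbut-2-enoyloxy]longipinan-1-one (longipinane locants) | C/C=C(/C)C(=O)O[C@@H]1C[C@@H](OC(=O)/C(C)=C\C)[C@]2(C)[C@@H]3[C@@H]([C@H]2C(=O)C[C@H]3C)C1(C)C | target

**Count and risks**

Total steps: 15. Longest linear sequence: 15 steps (from 1; 14 from 3).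

Step 10 (cyclobutane closure). The displacement at the hindered C5 centre may be too slow, so that O-alkylation of the enolate or loss of the silyl group under prolonged base takes over. Fallback: close the ring with a β-dicarbonyl dianion, which is a far stronger and purely carbon nucleophile with a single carbanionic site. Setting out from mesylate 12, Claisen formylation at the less hindered C2 (HCO2Et, NaH, THF, 0 °C) gives the 2-hydroxymethylene ketone F1. LiN(i-Pr)2 (2.2 equiv, THF, −78 to 0 °C) forms the dianion, whose only carbanionic site is C11; it displaces the mesylate to give the tetracyclic 2-hydroxymethylene ketone F2. Retro-Claisen deformylation (K2CO3, MeOH/H2O, rt) comes back to the route at 13.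

Step 12 (C7 oxygen). Conjugate borylation at a β-carbon flanked by quaternary C6 may be sluggish, and facial selectivity may be poor. Fallback: introduce the oxygen as a peroxide nucleophile and open the epoxide reductively. Setting out from enone 15, Weitz–Scheffer epoxidation (t-BuOOH, DBU, CH2Cl2, rt) gives the 7,8-epoxy ketone F3 together with its 7,8-diastereomer F4; the facial choice then rests on the substrate and the two are separated. SmI2 (THF/MeOH, −78 °C) cleaves the C8–O bond of F3 with retention at C7 and comes back to the route at 17.

Step 15 (second angeloylation). Acylation of the remaining neopentyl-type C7 hydroxyl by a branched acid may stall, and forcing it may isomerise the (Z)-alkenes. Fallback: build the second (Z)-alkene on the ester. Setting out from mono-angelate 20, acylation of the C7 hydroxyl with 2-[bis(2,2,2-trifluoroethoxy)phosphoryl]propanoyl chloride (pyridine, CH2Cl2, 0 °C to rt) gives the 7-phosphonopropionate F5. Still–Gennari olefination (KN(SiMe3)2, 18-crown-6, THF, −78 °C; acetaldehyde) forms the second (Z)-2-methylbut-2-enoate and comes back to the route at 21.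

**Further compounds**

F1 | step 10 | 2-hydroxymethylene derivative of mesylate 12 | C[C@]12CC(=O)/C(=C\O)[C@@H](C)[C@H]1[C@H](OS(C)(=O)=O)C(C)(C)[C@@H]3C[C@]23O[Si](CC)(CC)CC
F2 | step 10 | 2-hydroxymethylene derivative of tetracyclic ketone 13 | CC[Si](CC)(CC)O[C@]12C[C@H]1C(C)(C)[C@H]3[C@@H]4[C@H](C)/C(=C/O)C(=O)[C@H]3[C@]24C
F3 | step 12 | 7,8-epoxylongipinane-1,9-dione, epoxide oxygen on the face of the C7 oxygen of 17 | O1[C@@H]2[C@H]1C(=O)[C@]3(C)[C@@H]4[C@@H]([C@H]3C(=O)C[C@H]4C)C2(C)C
F4 | step 12 | 7,8-epoxylongipinane-1,9-dione, epoxide on the opposite face | O1[C@H]2[C@@H]1C(=O)[C@]3(C)[C@@H]4[C@@H]([C@H]3C(=O)C[C@H]4C)C2(C)C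
F5 | step 15 | 9-O-angeloyl-7-O-{2-[bis(2,2,2-trifluoroethoxy)phosphoryl]propanoyl} derivative of diol 18 | CC(C(=O)O[C@@H]1C[C@@H](OC(=O)/C(C)=C\C)[C@]2(C)[C@@H]3[C@@H]([C@H]2C(=O)C[C@H]3C)C1(C)C)P(=O)(OCC(F)(F)F)OCC(F)(F)F
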